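## Retrosynthetic overview

1. The succinimide is made last: C12–C13 by an Evans syn-aldol of the C12 aldehyde 20 with the amide-bearing acyl oxazolidinone 25, then imide closure with loss of the auxiliary.
2. Ring B decoration (7β-OAc, C8=CH2, 5α-H, 9α-H) comes from the cross-conjugated dienone 13 by α-face hydrogenation, C8 methylenation and Luche reduction; C11–C12 is attached at C9 by Negishi coupling on the β-chloroenone 11.
3. Key disconnection C1–C10: dearomative para-C-alkylation of phenol 10 closes ring A onto the aromatic ring B and creates the quaternary C10 under control of the two C–Cl centres.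
4. The 2α,3β-dichloride is set on the open chain by catalytic enantioselective anti-dichlorination of Z-allylic alcohol 6; the chain comes from 2,6-dichlorotoluene by α-arylation of isobutyraldehyde and Z-olefination; the phenol oxygen is added late by C–H borylation/oxidation.
5. Ring order: ring B (the benzene ring of the feedstock), then ring A (key step), then the succinimide ring.

Assumption: positions are given in labdane numbering (C1–C10 decalin, C11–C16 side chain, C17 exocyclic CH2; α below and β above the ring plane, C10 methyl β), and enolates or phenoxides are treated as reactive forms of the numbered compounds.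

## Route

Step 1
Reactants: 1 2,6-dichlorotoluene (3 equiv); 2 isobutyraldehyde
Product: 3 2-(3-chloro-2-methylphenyl)-2-methylpropanal
Conditions: Pd(OAc)2 (3 mol %), SPhos (6 mol %), Cs2CO3, 1,4-dioxane, 90 °C
Reagents that add atoms: none
Why: Palladium-catalysed α-arylation of the aldehyde enolate (Buchwald–Hartwig-type C–C coupling) at one of the two equivalent C–Cl bonds builds the quaternary benzylic C4 with both methyl groups in place, the excess of 1 and the added hindrance of the product holding it at mono-coupling; no stereocentre is formed.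

Step 2
Reactants: 3 2-(3-chloro-2-methylphenyl)-2-methylpropanal; 4 methyl bis(2,2,2-trifluoroethyl)phosphonoacetate
Product: 5 methyl (Z)-4-(3-chloro-2-methylphenyl)-4-methylpent-2-enoate
Conditions: KN(SiMe3)2, 18-crown-6, THF, −78 °C
Reagents that add atoms: none
Why: The Still–Gennari variant of the Horner–Wadsworth–Emmons olefination gives the Z-enoate under kinetic control, which is the alkene geometry that anti-dichlorination later converts into the threo 2,3-dichloride.

Step 3
Reactants: 5 methyl (Z)-4-(3-chloro-2-methylphenyl)-4-methylpent-2-enoate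
Product: 6 (Z)-4-(3-chloro-2-methylphenyl)-4-methylpent-2-en-1-ol
Conditions: i-Bu2AlH (2.5 equiv), CH2Cl2, −78 °C; aq. potassium sodium tartrate
Reagents that add atoms: none
Why: 1,2-Reduction of the enoate by the aluminium hydride at low temperature gives the allylic alcohol without changing the alkene geometry or touching the aryl chloride (ester reduction).

Step 4
Reactants: 6 (Z)-4-(3-chloro-2-methylphenyl)-4-methylpent-2-en-1-ol
Product: 7 (2R,3R)-2,3-dichloro-4-(3-chloro-2-methylphenyl)-4-methylpentan-1-ol
Conditions: t-BuOCl (1.2 equiv), ClTi(Oi-Pr)3 (1.2 equiv), Burns-type chiral tridentate (O,N,O) Schiff-base ligand (20 mol %, antipode that gives 2R,3R), hexanes, −20 °C, dark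
Reagents that add atoms: tert-butyl hypochlorite CC(C)(C)OCl; chlorotitanium triisopropoxide CC(C)O[Ti](Cl)(OC(C)C)OC(C)C
Why: Titanium-alkoxide-directed catalytic enantioselective dichlorination of an allylic alcohol (Burns-type), in which chloronium formation and backside opening by titanium-bound chloride give strict anti addition across the Z-alkene, so both C–Cl stereocentres (2R,3R) and the absolute configuration of the whole route are set here without any substitution at the neopentyl C3.

Step 5
Reactants: 7 (2R,3R)-2,3-dichloro-4-(3-chloro-2-methylphenyl)-4-methylpentan-1-ol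
Product: 8 (2R,3R)-2,3-dichloro-4-(3-chloro-2-methylphenyl)-4-methylpentyl methanesulfonate
Conditions: MsCl, Et3N, CH2Cl2, 0 °C
Reagents that add atoms: methanesulfonyl chloride CS(=O)(=O)Cl
Why: Sulfonylation of the primary alcohol turns C1 into the electrophile for ring closure, Et3N at 0 °C being too weak to close the chlorohydrin to an epoxide, and the stereocentres are untouched.

Step 6
Reactants: 8 (2R,3R)-2,3-dichloro-4-(3-chloro-2-methylphenyl)-4-methylpentyl methanesulfonate
Product: 10 (2R,3R)-2,3-dichloro-4-(3-chloro-5-hydroxy-2-methylphenyl)-4-methylpentyl methanesulfonate, via aryl pinacol boronate 9 (not isolated)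
Conditions: [Ir(OMe)(C8H12)]2 (1.5 mol %), 4,4′-di-tert-butyl-2,2′-bipyridine (3 mol %), B2pin2, THF, 80 °C; then KHSO5, acetone/H2O, 0 °C to rt
Reagents that add atoms: bis(pinacolato)diboron CC1(C)OB(OC1(C)C)B1OC(C)(C)C(C)(C)O1 (boryl group kept in 9 only); potassium peroxymonosulfate [K+].[O-]S(=O)(=O)OO (phenol oxygen)
Why: Sterically governed iridium-catalysed aromatic C–H borylation takes the only ring C–H without an ortho substituent (para to the methyl group, the future C7) and oxidation of the C–B bond in the same flask gives the phenol, so the ring B oxygen arrives after the electrophilic chlorination and without a protecting group.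

Step 7
Reactants: 10 (2R,3R)-2,3-dichloro-4-(3-chloro-5-hydroxy-2-methylphenyl)-4-methylpentyl methanesulfonate
Product: 11 (4aS,6R,7R)-4,6,7-trichloro-4a,8,8-trimethyl-5,6,7,8-tetrahydronaphthalen-2(4aH)-one (ring B 5,8-dien-7-one; 2α,3β,9-trichloro; 10β-methyl)
Conditions: Cs2CO3 (1.5 equiv), anhydrous MeCN (0.005 M), 40–60 °C
Reagents that add atoms: none
Why: Proposed new method: the caesium phenoxide alkylates through its para carbon (C10) on the tethered primary mesylate in a 6-exo-tet SN2 closure (closest known reaction type: Winstein–Masamune aryl participation, i.e. phenolate para-C-alkylation to cyclohexadienones), O-alkylation being geometrically impossible, and the new quaternary C10 is set by the two C–Cl centres because only the chair-like transition state with both chlorines equatorial avoids a syn-axial clash of the C2 chlorine with the axial C4 methyl and the forming axial C10 methyl, which gives the 10β-methyl isomer.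

Step 8
Reactants: 11 trichloro dienone; 12 (1,3-dioxolan-2-ylmethyl)zinc bromide
Product: 13 (4aR,6R,7R)-6,7-dichloro-4-(1,3-dioxolan-2-ylmethyl)-4a,8,8-trimethyl-5,6,7,8-tetrahydronaphthalen-2(4aH)-one
Conditions: Pd(OAc)2 (5 mol %), SPhos (10 mol %), THF, 50 °C
Reagents that add atoms: none
Why: Negishi cross-coupling at the β-chloroenone carbon (a vinylogous acid chloride that undergoes oxidative addition readily) installs C11–C12 as a masked aldehyde while the unactivated secondary alkyl chlorides and the ketone are inert to catalyst and organozinc; no stereocentre is formed.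

Step 9
Reactants: 13 dioxolanylmethyl dienone
Product: 14 (4S,4aR,6R,7R,8aR)-6,7-dichloro-4-(1,3-dioxolan-2-ylmethyl)-4a,8,8-trimethyloctahydronaphthalen-2(1H)-one (trans-decalin-7-one; 5α-H; 9α-H)
Conditions: H2 (4 atm), Pd/C (10 wt %), EtOAc, rt
Reagents that add atoms: none
Why: Heterogeneous catalytic hydrogenation delivers hydrogen to both enone double bonds from the α-face, anti to the axial C10 and C4 methyl groups, setting 9α-H (side chain β, equatorial) and 5α-H (trans ring fusion) as in hydrogenations of angularly methylated dienones and 5-en-7-ones, while the secondary alkyl chlorides and the dioxolane survive neutral Pd/C.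

Step 10
Reactants: 14 trans-decalin-7-one
Product: 17 (4R,4aR,6R,7R,8aR)-6,7-dichloro-4-(1,3-dioxolan-2-ylmethyl)-4a,8,8-trimethyl-3-methylideneoctahydronaphthalen-2(1H)-one (8(17)-en-7-one), via Mannich base 15 (not isolated), via trimethylammonium iodide 16 (not isolated)
Conditions: LiN(SiMe3)2 (1.05 equiv), THF, −78 °C; CH2=NMe2+ I−, −78 °C to rt; then MeI, rt; then aq. NaHCO3, CH2Cl2
Reagents that add atoms: N,N-dimethylmethyleneiminium iodide C=[N+](C)C.[I-]; iodomethane CI (methyl kept in 16 only)
Why: Kinetic deprotonation removes the more accessible axial 8β-hydrogen (the 6β-hydrogen is shielded by both the C10 and the axial C4 methyl groups), and Mannich alkylation followed by Hofmann-type elimination of the quaternised amine gives the exocyclic enone (ketone α-methylenation), the C8 stereocentre of 15 and 16 being destroyed in the elimination.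

Step 11
Reactants: 17 exocyclic enone
Product: 18 (2S,4R,4aR,6R,7R,8aR)-6,7-dichloro-4-(1,3-dioxolan-2-ylmethyl)-4a,8,8-trimethyl-3-methylidenedecahydronaphthalen-2-ol (7β-ol)
Conditions: NaBH4, CeCl3·7H2O, MeOH, −78 to −20 °C
Reagents that add atoms: none
Why: Luche 1,2-reduction, in which the small borohydride adds along the axial trajectory from the α-face to give the equatorial 7β-alcohol while cerium suppresses conjugate reduction of the exocyclic enone.

Step 12
Reactants: 18 7β-ol
Product: 19 7β-acetate of 18 (7β-acetoxy-2α,3β-dichloro-8(17)-ene bearing the C9 dioxolanylmethyl group)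
Conditions: Ac2O, pyridine, DMAP (cat.), CH2Cl2, rt
Reagents that add atoms: acetic anhydride CC(=O)OC(C)=O
Why: DMAP-catalysed acylation of the only hydroxyl group fixes the C7 acetate of the target before the C12 hydroxyl is created.

Step 13
Reactants: 19 7β-acetate
Product: 20 7β-acetoxy-2α,3β-dichloro-13,14,15,16-tetranorlabd-8(17)-en-12-al
Conditions: PPTS (0.3 equiv), acetone/H2O (9:1), 55 °C
Reagents that add atoms: water O
Why: Mild acid-catalysed acetal hydrolysis releases the aldehyde, pyridinium tosylate in wet acetone being too weak to ionise the allylic acetate or isomerise the exocyclic alkene.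

Step 14
Reactants: 21 (R)-4-benzyl-1,3-oxazolidin-2-one; 22 succinic anhydride
Product: 23 4-[(4R)-4-benzyl-2-oxo-1,3-oxazolidin-3-yl]-4-oxobutanoic acid
Conditions: n-BuLi, THF, −78 °C; then 22, −78 to 0 °C; aq. HCl work-up
Reagents that add atoms: none
Why: N-Acylation of the lithiated oxazolidinone by ring-opening of the cyclic anhydride gives the imide acid in one operation.

Step 15
Reactants: 23 imide acid
Product: 25 4-[(4R)-4-benzyl-2-oxo-1,3-oxazolidin-3-yl]-4-oxobutanamide, via isobutyl carbonic anhydride 24 (not isolated)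
Conditions: i-BuOCOCl, N-methylmorpholine, THF, −15 °C; then NH3 (0.5 M in dioxane), −15 to 0 °C
Reagents that add atoms: isobutyl chloroformate CC(C)COC(Cl)=O (atoms kept in 24 only); ammonia N
Why: Mixed carbonic anhydride activation of the distal carboxylic acid and ammonolysis at low temperature give the primary amide, the far more electrophilic mixed anhydride reacting before the acyl oxazolidinone.

Step 16
Reactants: 20 C12 aldehyde; 25 amide-bearing acyl oxazolidinone
Product: 26 (4R)-4-benzyl-3-[(2R,3S)-2-(2-amino-2-oxoethyl)-3-hydroxy-4-(C9 of the 7β-acetoxy-2α,3β-dichlorolabd-8(17)-ene core)butanoyl]-1,3-oxazolidin-2-one (12S,13R syn-aldol adduct)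
Conditions: 25, Bu2BOTf (2.2 equiv), i-Pr2NEt (2.6 equiv), CH2Cl2, 0 °C; then 20, −78 to 0 °C; pH 7 buffer, MeOH, H2O2, 0 °C
Reagents that add atoms: none
Why: Evans syn-aldol reaction, in which the Z-boron enolate of the imide (the second equivalent of boron triflate ties up the primary amide) adds through a closed Zimmerman–Traxler transition state on the enolate face opposite the benzyl group, so the (R)-auxiliary sets 12S and 13R independently of the remote decalin stereocentres.

Step 17
Reactants: 26 syn-aldol adduct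
Product: 27 haterumaimide A
Conditions: DBU (0.5 equiv), THF, 0 °C to rt; aq. NH4Cl
Reagents that add atoms: none
Why: Base-promoted 5-exo-trig attack of the primary amide nitrogen on the activated exocyclic imide carbonyl (intramolecular N-acyl transfer, the reaction type of aspartimide formation) closes the succinimide and expels the auxiliary without touching the acetate, and the acidic imide N–H that forms buffers the base and protects C13 from epimerisation.

## Compound list

1 | 2,6-dichlorotoluene | Cc1c(Cl)cccc1Cl | starting material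
2 | isobutyraldehyde (2-methylpropanal) | CC(C)C=O | starting material
3 | 2-(3-chloro-2-methylphenyl)-2-methylpropanal | Cc1c(Cl)cccc1C(C)(C)C=O | intermediate
4 | methyl bis(2,2,2-trifluoroethyl)phosphonoacetate | COC(=O)CP(=O)(OCC(F)(F)F)OCC(F)(F)F | starting material
5 | methyl (Z)-4-(3-chloro-2-methylphenyl)-4-methylpent-2-enoate | COC(=O)/C=C\C(C)(C)c1cccc(Cl)c1C | intermediate
6 | (Z)-4-(3-chloro-2-methylphenyl)-4-methylpent-2-en-1-ol | OC/C=C\C(C)(C)c1cccc(Cl)c1C | intermediate
7 | (2R,3R)-2,3-dichloro-4-(3-chloro-2-methylphenyl)-4-methylpentan-1-ol | Cc1c(Cl)cccc1C(C)(C)[C@@H](Cl)[C@H](Cl)CO | intermediate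
8 | (2R,3R)-2,3-dichloro-4-(3-chloro-2-methylphenyl)-4-methylpentyl methanesulfonate | Cc1c(Cl)cccc1C(C)(C)[C@@H](Cl)[C@H](Cl)COS(C)(=O)=O | intermediate
9 | (2R,3R)-2,3-dichloro-4-[3-chloro-2-methyl-5-(4,4,5,5-tetramethyl-1,3,2-dioxaborolan-2-yl)phenyl]-4-methylpentyl methanesulfonate | Cc1c(Cl)cc(B2OC(C)(C)C(C)(C)O2)cc1C(C)(C)[C@@H](Cl)[C@H](Cl)COS(C)(=O)=O | intermediate
10 | (2R,3R)-2,3-dichloro-4-(3-chloro-5-hydroxy-2-methylphenyl)-4-methylpentyl methanesulfonate | Cc1c(Cl)cc(O)cc1C(C)(C)[C@@H](Cl)[C@H](Cl)COS(C)(=O)=O | intermediate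
11 | (4aS,6R,7R)-4,6,7-trichloro-4a,8,8-trimethyl-5,6,7,8-tetrahydronaphthalen-2(4aH)-one | O=C1C=C2C(C)(C)[C@@H](Cl)[C@H](Cl)C[C@]2(C)C(Cl)=C1 | intermediate
12 | (1,3-dioxolan-2-ylmethyl)zinc bromide | Br[Zn]CC1OCCO1 | starting material
13 | (4aR,6R,7R)-6,7-dichloro-4-(1,3-dioxolan-2-ylmethyl)-4a,8,8-trimethyl-5,6,7,8-tetrahydronaphthalen-2(4aH)-one | O=C1C=C2C(C)(C)[C@@H](Cl)[C@H](Cl)C[C@]2(C)C(CC3OCCO3)=C1 | intermediate
14 | (4S,4aR,6R,7R,8aR)-6,7-dichloro-4-(1,3-dioxolan-2-ylmethyl)-4a,8,8-trimethyloctahydronaphthalen-2(1H)-one | C1C(=O)C[C@H]2C(C)(C)[C@@H](Cl)[C@H](Cl)C[C@]2(C)[C@H]1CC1OCCO1 | intermediate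
15 | 8-[(dimethylamino)methyl] derivative of 14 (C8 epimers, inconsequential) | CN(C)CC1C(=O)C[C@H]2C(C)(C)[C@@H](Cl)[C@H](Cl)C[C@]2(C)[C@H]1CC1OCCO1 | intermediate
16 | 8-[(trimethylammonio)methyl] derivative of 14, iodide | C[N+](C)(C)CC1C(=O)C[C@H]2C(C)(C)[C@@H](Cl)[C@H](Cl)C[C@]2(C)[C@H]1CC1OCCO1.[I-] | intermediate
17 | (4R,4aR,6R,7R,8aR)-6,7-dichloro-4-(1,3-dioxolan-2-ylmethyl)-4a,8,8-trimethyl-3-methylideneoctahydronaphthalen-2(1H)-one | C=C1C(=O)C[C@H]2C(C)(C)[C@@H](Cl)[C@H](Cl)C[C@]2(C)[C@H]1CC1OCCO1 | intermediate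
18 | (2S,4R,4aR,6R,7R,8aR)-6,7-dichloro-4-(1,3-dioxolan-2-ylmethyl)-4a,8,8-trimethyl-3-methylidenedecahydronaphthalen-2-ol (7β-ol) | C=C1[C@@H](O)C[C@H]2C(C)(C)[C@@H](Cl)[C@H](Cl)C[C@]2(C)[C@H]1CC1OCCO1 | intermediate
19 | acetate of 18 (7β-OAc) | C=C1[C@@H](OC(C)=O)C[C@H]2C(C)(C)[C@@H](Cl)[C@H](Cl)C[C@]2(C)[C@H]1CC1OCCO1 | intermediate
20 | 7β-acetoxy-2α,3β-dichloro-13,14,15,16-tetranorlabd-8(17)-en-12-al | C=C1[C@@H](OC(C)=O)C[C@H]2C(C)(C)[C@@H](Cl)[C@H](Cl)C[C@]2(C)[C@H]1CC=O | intermediate
21 | (R)-4-benzyl-1,3-oxazolidin-2-one | O=C1N[C@H](Cc2ccccc2)CO1 | starting material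
22 | succinic anhydride | O=C1CCC(=O)O1 | starting material
23 | 4-[(4R)-4-benzyl-2-oxo-1,3-oxazolidin-3-yl]-4-oxobutanoic acid | OC(=O)CCC(=O)N1[C@H](Cc2ccccc2)COC1=O | intermediate
24 | mixed isobutyl carbonic anhydride of 23 | CC(C)COC(=O)OC(=O)CCC(=O)N1[C@H](Cc2ccccc2)COC1=O | intermediate
25 | 4-[(4R)-4-benzyl-2-oxo-1,3-oxazolidin-3-yl]-4-oxobutanamide | NC(=O)CCC(=O)N1[C@H](Cc2ccccc2)COC1=O | intermediate
26 | Evans syn-aldol adduct (12S,13R; acyl oxazolidinone at C16, primary amide at C15) | C=C1[C@@H](OC(C)=O)C[C@H]2C(C)(C)[C@@H](Cl)[C@H](Cl)C[C@]2(C)[C@H]1C[C@H](O)[C@H](C(=O)N1[C@H](Cc3ccccc3)COC1=O)CC(N)=O | intermediate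
27 | haterumaimide A | C=C1[C@@H](OC(C)=O)C[C@H]2C(C)(C)[C@@H](Cl)[C@H](Cl)C[C@]2(C)[C@H]1C[C@H](O)[C@H]1CC(=O)NC1=O | target

## Step count and risks

Total step count: 17 (15 on the main line plus 2 for the aldol partner 25).
Longest linear sequence: 15 steps (steps 1–13, 16, 17, from 2,6-dichlorotoluene).

The three steps most likely to fail:

Step 7 (dearomative ring A closure). The phenoxide can also alkylate through the ortho carbon C6, which would give a re-aromatised tetralinol instead of dienone 11. The fallback blocks both ortho positions and sets out from 10. Ortho-chlorination with SO2Cl2 (2.1 equiv) and a catalytic secondary amine gives (2R,3R)-2,3-dichloro-4-methyl-4-(2,4,5-trichloro-3-hydroxy-6-methylphenyl)pentyl methanesulfonate F1. Cs2CO3 in MeCN can then alkylate only at the para carbon and gives (4aS,6R,7R)-1,3,4,6,7-pentachloro-4a,8,8-trimethyl-5,6,7,8-tetrahydronaphthalen-2(4aH)-one F2. Negishi coupling with 12 at the activated β-chloro position (the α-chloroenone C–Cl bonds are much less reactive) gives (4aR,6R,7R)-1,3,6,7-tetrachloro-4-(1,3-dioxolan-2-ylmethyl)-4a,8,8-trimethyl-5,6,7,8-tetrahydronaphthalen-2(4aH)-one F3. Hydrogenation over Pd/C with Et3N saturates both double bonds from the α-face and hydrogenolyses the two chlorines next to the carbonyl, so the route is rejoined at 14.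

Step 4 (enantioselective dichlorination). The Z-alkene carries a tert-alkyl group and may react slowly or with low ee. The fallback sets out from 6 and gives up asymmetric catalysis: Et4NCl3 in CH2Cl2 at 0 °C gives the racemic threo-dichloride, that is 7 together with its enantiomer (2S,3S)-2,3-dichloro-4-(3-chloro-2-methylphenyl)-4-methylpentan-1-ol F4. The two are separated by preparative chiral SFC and the route is rejoined at 7, at the cost of half the material.

Step 10 (regioselective methylenation). Enolisation of 14 toward C6 would put the methylene on the wrong side of the ketone. The fallback sets out from 13 and makes the C8 enolate regiospecifically. [(Ph3P)CuH]6 adds hydride to C9 of the less hindered enone from the α-face, and trapping the copper enolate with CH2=NMe2+ I− gives the 8-[(dimethylamino)methyl]-5-en-7-one F5. Hydrogenation over Pd/C then reduces the remaining C5=C6 bond from the α-face and the route is rejoined at 15 (now isolated), which is quaternised and eliminated to 17 as in step 10.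

## Further compounds

F1 | step 7 | (2R,3R)-2,3-dichloro-4-methyl-4-(2,4,5-trichloro-3-hydroxy-6-methylphenyl)pentyl methanesulfonate | Cc1c(Cl)c(Cl)c(O)c(Cl)c1C(C)(C)[C@@H](Cl)[C@H](Cl)COS(C)(=O)=O
F2 | step 7 | (4aS,6R,7R)-1,3,4,6,7-pentachloro-4a,8,8-trimethyl-5,6,7,8-tetrahydronaphthalen-2(4aH)-one | O=C1C(Cl)=C2C(C)(C)[C@@H](Cl)[C@H](Cl)C[C@]2(C)C(Cl)=C1Cl
F3 | step 7 | (4aR,6R,7R)-1,3,6,7-tetrachloro-4-(1,3-dioxolan-2-ylmethyl)-4a,8,8-trimethyl-5,6,7,8-tetrahydronaphthalen-2(4aH)-one | O=C1C(Cl)=C2C(C)(C)[C@@H](Cl)[C@H](Cl)C[C@]2(C)C(CC3OCCO3)=C1Cl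
F4 | step 4 | (2S,3S)-2,3-dichloro-4-(3-chloro-2-methylphenyl)-4-methylpentan-1-ol | Cc1c(Cl)cccc1C(C)(C)[C@H](Cl)[C@@H](Cl)CO
F5 | step 10 | (4S,4aR,6R,7R)-6,7-dichloro-3-[(dimethylamino)methyl]-4-(1,3-dioxolan-2-ylmethyl)-4a,8,8-trimethyl-4,4a,5,6,7,8-hexahydronaphthalen-2(3H)-one (C8 epimers) | CN(C)CC1C(=O)C=C2C(C)(C)[C@@H](Cl)[C@H](Cl)C[C@]2(C)[C@H]1CC1OCCO1
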